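**Assumption:** the target SMILES carries no stereodescriptor, so the 8,8''-biaryl axis is taken as unspecified and every biaryl compound below is made and drawn as the racemate.

## Retrosynthetic overview

1. Target 18 comes from penta-O-benzyl biflavone 17 by hydrogenolysis; the single 4'-OMe is the only ether that stays.
2. 17 comes from bichalcone 15: both pyranone rings (ring C and ring C'') are closed last, together, in one I2/DMSO oxidative cyclisation.
3. 15 comes from biaryl bis(2-hydroxyacetophenone) 9 by two successive intermolecular Claisen–Schmidt aldol condensations, first with 4-methoxybenzaldehyde, then with 4-(benzyloxy)benzaldehyde (key C–C bonds; the B rings arrive ready-made).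
4. 9 comes from Ullmann homocoupling of iodide 7, which sets the biaryl bond early between two ready-made A rings, followed by MOM removal.
5. 7 comes from phloroacetophenone 1 by 4,6-di-O-benzylation, C3 iodination and 2-O-MOM protection.

## Route

Step 1
Reactants: 1 2',4',6'-trihydroxyacetophenone; 2 benzyl bromide
Product: 3 1-[2,4-bis(benzyloxy)-6-hydroxyphenyl]ethan-1-one
Conditions: BnBr (2.1 equiv), K2CO3 (2.2 equiv), DMF, 0 °C to rt
Reagents that add atoms: benzyl bromide (2), BrCc1ccccc1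
Why: Williamson etherification stops at the 4,6-diether because the remaining ortho OH is hydrogen-bonded to the acetyl group and much less nucleophilic.

Step 2
Reactants: 3 1-[2,4-bis(benzyloxy)-6-hydroxyphenyl]ethan-1-one; 4 N-iodosuccinimide
Product: 5 1-[4,6-bis(benzyloxy)-2-hydroxy-3-iodophenyl]ethan-1-one
Conditions: NIS (1.05 equiv), TFA (0.2 equiv), MeCN, 0 °C to rt, dark
Reagents that add atoms: N-iodosuccinimide (4), O=C1CCC(=O)N1I
Why: Electrophilic aromatic iodination of 2-hydroxy-4,6-dialkoxyacetophenones goes ortho to the chelated phenol (C3), the position that becomes C8 of the flavone; the regiochemistry is checked by NOE/HMBC of the remaining ring proton.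

Step 3
Reactants: 5 1-[4,6-bis(benzyloxy)-2-hydroxy-3-iodophenyl]ethan-1-one; 6 chloromethyl methyl ether
Product: 7 1-[4,6-bis(benzyloxy)-3-iodo-2-(methoxymethoxy)phenyl]ethan-1-one
Conditions: NaH (1.2 equiv), MOMCl (1.5 equiv), DMF, 0 °C to rt
Reagents that add atoms: chloromethyl methyl ether (6), COCCl
Why: O-alkylation of the sodium phenoxide masks the phenol for the copper coupling with an acetal that can later be removed without touching the benzyl ethers.

Step 4
Reactants: 7 1-[4,6-bis(benzyloxy)-3-iodo-2-(methoxymethoxy)phenyl]ethan-1-one (2 molecules)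
Product: 8 1,1'-[4,4',6,6'-tetrakis(benzyloxy)-2,2'-bis(methoxymethoxy)[1,1'-biphenyl]-3,3'-diyl]di(ethan-1-one)
Conditions: activated Cu powder (6 equiv), degassed DMF, 150 °C, 16 h
Reagents that add atoms: none
Why: Classical Ullmann homocoupling of a 2,6-dialkoxyaryl iodide gives the symmetrical tetra-ortho-substituted biaryl, with no cross-selectivity issue because both halves are identical.

Step 5
Reactants: 8 bis-MOM biaryl diketone
Product: 9 1,1'-[4,4',6,6'-tetrakis(benzyloxy)-2,2'-dihydroxy[1,1'-biphenyl]-3,3'-diyl]di(ethan-1-one)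
Conditions: 3 M HCl (aq.), MeOH/THF, 50 °C
Reagents that add atoms: none
Why: Acid-catalysed acetal methanolysis removes only the MOM groups (benzyl ethers are inert to dilute HCl) and frees exactly the two phenols flanked by the biaryl bond and the acetyl groups.

Step 6
Reactants: 9 biaryl bis(2-hydroxyacetophenone); 10 4-methoxybenzaldehyde
Product: 12 (E)-1-[3'-acetyl-4,4',6,6'-tetrakis(benzyloxy)-2,2'-dihydroxy[1,1'-biphenyl]-3-yl]-3-(4-methoxyphenyl)prop-2-en-1-one, via β-hydroxy ketone 11 (not isolated)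
Conditions: 9 (2.5 equiv), 10 (1.0 equiv), KOH (50% aq.), EtOH/THF, rt, 24 h; then 1 M HCl; excess 9 recovered by chromatography
Reagents that add atoms: 4-methoxybenzaldehyde (10), COc1ccc(C=O)cc1
Why: Intermolecular Claisen–Schmidt aldol condensation gives the E-enone by E1cB dehydration; running it with the diketone in excess makes the mono-chalcone the main product, and the new stereocentre of 11 is lost on dehydration.

Step 7
Reactants: 12 mono-chalcone; 13 4-(benzyloxy)benzaldehyde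
Product: 15 (E)-3-[4-(benzyloxy)phenyl]-1-{4,4',6,6'-tetrakis(benzyloxy)-2,2'-dihydroxy-3'-[(E)-3-(4-methoxyphenyl)prop-2-enoyl][1,1'-biphenyl]-3-yl}prop-2-en-1-one, via β-hydroxy ketone 14 (not isolated)
Conditions: 13 (3 equiv), KOH (50% aq.), EtOH/THF, rt, 48 h; then 1 M HCl
Reagents that add atoms: 4-(benzyloxy)benzaldehyde (13), O=Cc1ccc(OCc2ccccc2)cc1
Why: A second Claisen–Schmidt aldol condensation on the remaining methyl ketone places the other B ring; the first chalcone, present as its phenoxide, is a poor Michael acceptor and does not undergo retro-aldol exchange at room temperature.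

Step 8
Reactants: 15 unsymmetrical bichalcone
Product: 17 5,7-bis(benzyloxy)-8-{5,7-bis(benzyloxy)-2-[4-(benzyloxy)phenyl]-4-oxo-4H-chromen-8-yl}-2-(4-methoxyphenyl)-4H-chromen-4-one, via bis-flavanone 16 (not isolated)
Conditions: I2 (0.2 equiv), DMSO, 130 °C, 3 h; then aq. Na2S2O3
Reagents that add atoms: none
Why: Iodine-catalysed oxidative cyclisation of 2'-hydroxychalcones (oxa-Michael closure, then iodination/HI elimination with DMSO as terminal oxidant) forms both pyranone rings at once; it is run only after both methyl ketones are consumed, since I2/DMSO would oxidise a free acetyl group.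

Step 9
Reactants: 17 penta-O-benzyl biflavone
Product: 18 5,7-dihydroxy-8-[5,7-dihydroxy-2-(4-hydroxyphenyl)-4-oxo-4H-chromen-8-yl]-2-(4-methoxyphenyl)-4H-chromen-4-one (4'-O-methylcupressuflavone)
Conditions: H2 (1 atm), Pd/C (10% Pd on carbon), THF/MeOH, rt, stopped at full conversion
Reagents that add atoms: none
Why: Catalytic hydrogenolysis cleaves the five benzyl ethers, while the aryl methyl ether and the vinylogous-ester C2=C3 bonds of the flavones are not reduced under balloon pressure at room temperature.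

## Compound list

1 | 2',4',6'-trihydroxyacetophenone (phloroacetophenone) | CC(=O)c1c(O)cc(O)cc1O | starting material
2 | benzyl bromide | BrCc1ccccc1 | starting material
3 | 1-[2,4-bis(benzyloxy)-6-hydroxyphenyl]ethan-1-one | CC(=O)c1c(O)cc(OCc2ccccc2)cc1OCc1ccccc1 | intermediate
4 | N-iodosuccinimide | O=C1CCC(=O)N1I | starting material
5 | 1-[4,6-bis(benzyloxy)-2-hydroxy-3-iodophenyl]ethan-1-one | CC(=O)c1c(O)c(I)c(OCc2ccccc2)cc1OCc1ccccc1 | intermediate
6 | chloromethyl methyl ether | COCCl | starting material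
7 | 1-[4,6-bis(benzyloxy)-3-iodo-2-(methoxymethoxy)phenyl]ethan-1-one | CC(=O)c1c(OCOC)c(I)c(OCc2ccccc2)cc1OCc1ccccc1 | intermediate
8 | 1,1'-[4,4',6,6'-tetrakis(benzyloxy)-2,2'-bis(methoxymethoxy)[1,1'-biphenyl]-3,3'-diyl]di(ethan-1-one), racemic axis | CC(=O)c1c(OCOC)c(-c2c(OCOC)c(C(C)=O)c(OCc3ccccc3)cc2OCc2ccccc2)c(OCc2ccccc2)cc1OCc1ccccc1 | intermediate
9 | 1,1'-[4,4',6,6'-tetrakis(benzyloxy)-2,2'-dihydroxy[1,1'-biphenyl]-3,3'-diyl]di(ethan-1-one), racemic axis | CC(=O)c1c(O)c(-c2c(O)c(C(C)=O)c(OCc3ccccc3)cc2OCc2ccccc2)c(OCc2ccccc2)cc1OCc1ccccc1 | intermediate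
10 | 4-methoxybenzaldehyde | COc1ccc(C=O)cc1 | starting material
11 | 1-[3'-acetyl-4,4',6,6'-tetrakis(benzyloxy)-2,2'-dihydroxy[1,1'-biphenyl]-3-yl]-3-hydroxy-3-(4-methoxyphenyl)propan-1-one, mixture of stereoisomers | COc1ccc(C(O)CC(=O)c2c(O)c(-c3c(O)c(C(C)=O)c(OCc4ccccc4)cc3OCc3ccccc3)c(OCc3ccccc3)cc2OCc2ccccc2)cc1 | intermediate (not isolated)
12 | (E)-1-[3'-acetyl-4,4',6,6'-tetrakis(benzyloxy)-2,2'-dihydroxy[1,1'-biphenyl]-3-yl]-3-(4-methoxyphenyl)prop-2-en-1-one, racemic axis | COc1ccc(/C=C/C(=O)c2c(O)c(-c3c(O)c(C(C)=O)c(OCc4ccccc4)cc3OCc3ccccc3)c(OCc3ccccc3)cc2OCc2ccccc2)cc1 | intermediate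
13 | 4-(benzyloxy)benzaldehyde | O=Cc1ccc(OCc2ccccc2)cc1 | starting material
14 | (E)-1-[4,4',6,6'-tetrakis(benzyloxy)-3'-{3-[4-(benzyloxy)phenyl]-3-hydroxypropanoyl}-2,2'-dihydroxy[1,1'-biphenyl]-3-yl]-3-(4-methoxyphenyl)prop-2-en-1-one, mixture of stereoisomers | COc1ccc(/C=C/C(=O)c2c(O)c(-c3c(O)c(C(=O)CC(O)c4ccc(OCc5ccccc5)cc4)c(OCc4ccccc4)cc3OCc3ccccc3)c(OCc3ccccc3)cc2OCc2ccccc2)cc1 | intermediate (not isolated)
15 | (E)-3-[4-(benzyloxy)phenyl]-1-{4,4',6,6'-tetrakis(benzyloxy)-2,2'-dihydroxy-3'-[(E)-3-(4-methoxyphenyl)prop-2-enoyl][1,1'-biphenyl]-3-yl}prop-2-en-1-one, racemic axis | COc1ccc(/C=C/C(=O)c2c(O)c(-c3c(O)c(C(=O)/C=C/c4ccc(OCc5ccccc5)cc4)c(OCc4ccccc4)cc3OCc3ccccc3)c(OCc3ccccc3)cc2OCc2ccccc2)cc1 | intermediate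
16 | 5,7-bis(benzyloxy)-8-{5,7-bis(benzyloxy)-2-[4-(benzyloxy)phenyl]-4-oxochroman-8-yl}-2-(4-methoxyphenyl)chroman-4-one (8,8''-biflavanone), mixture of stereoisomers | COc1ccc(C2CC(=O)c3c(OCc4ccccc4)cc(OCc4ccccc4)c(-c4c(OCc5ccccc5)cc(OCc5ccccc5)c5c4OC(c4ccc(OCc6ccccc6)cc4)CC5=O)c3O2)cc1 | intermediate (not isolated)
17 | 5,7-bis(benzyloxy)-8-{5,7-bis(benzyloxy)-2-[4-(benzyloxy)phenyl]-4-oxo-4H-chromen-8-yl}-2-(4-methoxyphenyl)-4H-chromen-4-one, racemic axis | COc1ccc(-c2cc(=O)c3c(OCc4ccccc4)cc(OCc4ccccc4)c(-c4c(OCc5ccccc5)cc(OCc5ccccc5)c5c(=O)cc(-c6ccc(OCc7ccccc7)cc6)oc45)c3o2)cc1 | intermediate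
18 | 5,7-dihydroxy-8-[5,7-dihydroxy-2-(4-hydroxyphenyl)-4-oxo-4H-chromen-8-yl]-2-(4-methoxyphenyl)-4H-chromen-4-one (4'-O-methylcupressuflavone, CNP0322111.0) | COc1ccc(-c2cc(=O)c3c(O)cc(O)c(-c4c(O)cc(O)c5c(=O)cc(-c6ccc(O)cc6)oc45)c3o2)cc1 | target

## Summary

Total step count: 9. Longest linear sequence: 9 steps (1 to 18).

**Steps most likely to fail**

- **Step 4 (Ullmann homocoupling).** The tetra-ortho-substituted biaryl forms slowly and protodeiodination of 7 competes. Fallback, setting out from 7 and coming back at 8: half of 7 is borylated (bis(pinacolato)diboron, PdCl2(dppf), KOAc, dioxane, 90 °C) to 1-[4,6-bis(benzyloxy)-2-(methoxymethoxy)-3-(4,4,5,5-tetramethyl-1,3,2-dioxaborolan-2-yl)phenyl]ethan-1-one F1. F1 is then cross-coupled with the other half of 7 in a Suzuki–Miyaura reaction tuned for hindered partners (Pd(OAc)2, SPhos, K3PO4, toluene/water, 100 °C) to give 8.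

- **Step 6 (mono-condensation of the symmetrical diketone).** The two acetyl groups react independently, so bis-chalcone and unreacted 9 always accompany 12 and the yield rests on separation and recycling. Fallback, setting out from 5 and coming back at 17, builds each flavone half separately so that no statistical step remains:
  - Claisen–Schmidt condensation of 5 with 10 (KOH, EtOH/THF, rt) gives (E)-1-[4,6-bis(benzyloxy)-2-hydroxy-3-iodophenyl]-3-(4-methoxyphenyl)prop-2-en-1-one F2, which I2 (cat.)/DMSO at 130 °C cyclises to 5,7-bis(benzyloxy)-8-iodo-2-(4-methoxyphenyl)-4H-chromen-4-one F3.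
  - In the same way 5 and 13 give (E)-1-[4,6-bis(benzyloxy)-2-hydroxy-3-iodophenyl]-3-[4-(benzyloxy)phenyl]prop-2-en-1-one F4 and then 5,7-bis(benzyloxy)-2-[4-(benzyloxy)phenyl]-8-iodo-4H-chromen-4-one F5.
  - F5 is borylated (bis(pinacolato)diboron, PdCl2(dppf), KOAc, dioxane, 90 °C) to 5,7-bis(benzyloxy)-2-[4-(benzyloxy)phenyl]-8-(4,4,5,5-tetramethyl-1,3,2-dioxaborolan-2-yl)-4H-chromen-4-one F6.
  - Suzuki–Miyaura coupling of F3 with F6 (Pd(OAc)2, SPhos, K3PO4, toluene/water, 100 °C) gives 17.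

- **Step 8 (double oxidative cyclisation).** HI formed at 130 °C can cleave the 5-O-benzyl ethers or iodinate C6, and the reaction can stall at the flavanone stage. Fallback, setting out from 15 and coming back at 17: the bichalcone is first cyclised under mild base (NaOAc, EtOH/THF, reflux) to the bis-flavanone 16, which is isolated. It is then dehydrogenated with DDQ (2.5 equiv, dioxane, reflux) to 17, so no iodine or HI is present.

## Further compounds

F1 | step 4 | 1-[4,6-bis(benzyloxy)-2-(methoxymethoxy)-3-(4,4,5,5-tetramethyl-1,3,2-dioxaborolan-2-yl)phenyl]ethan-1-one | CC(=O)c1c(OCOC)c(B2OC(C)(C)C(C)(C)O2)c(OCc2ccccc2)cc1OCc1ccccc1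
F2 | step 6 | (E)-1-[4,6-bis(benzyloxy)-2-hydroxy-3-iodophenyl]-3-(4-methoxyphenyl)prop-2-en-1-one | COc1ccc(/C=C/C(=O)c2c(O)c(I)c(OCc3ccccc3)cc2OCc2ccccc2)cc1
F3 | step 6 | 5,7-bis(benzyloxy)-8-iodo-2-(4-methoxyphenyl)-4H-chromen-4-one | COc1ccc(-c2cc(=O)c3c(OCc4ccccc4)cc(OCc4ccccc4)c(I)c3o2)cc1
F4 | step 6 | (E)-1-[4,6-bis(benzyloxy)-2-hydroxy-3-iodophenyl]-3-[4-(benzyloxy)phenyl]prop-2-en-1-one | O=C(/C=C/c1ccc(OCc2ccccc2)cc1)c1c(O)c(I)c(OCc2ccccc2)cc1OCc1ccccc1
F5 | step 6 | 5,7-bis(benzyloxy)-2-[4-(benzyloxy)phenyl]-8-iodo-4H-chromen-4-one | O=c1cc(-c2ccc(OCc3ccccc3)cc2)oc2c(I)c(OCc3ccccc3)cc(OCc3ccccc3)c12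
F6 | step 6 | 5,7-bis(benzyloxy)-2-[4-(benzyloxy)phenyl]-8-(4,4,5,5-tetramethyl-1,3,2-dioxaborolan-2-yl)-4H-chromen-4-one | O=c1cc(-c2ccc(OCc3ccccc3)cc2)oc2c(B3OC(C)(C)C(C)(C)O3)c(OCc3ccccc3)cc(OCc3ccccc3)c12
F0 | step 8 | none | none
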